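The easy step is to add Z and D at the last reading of a run and ask how many lifetimes of the pair have passed: the natural log of charged over left. X, which is single-handed, turns Z into E and D into J with the help of L.

in all of them: Z 0.10 M; D 0.10 M
- west: L 0.40 M; X 1 mM; run made earlier
- south-east: L 0.40 M; X 4 mM; run made earlier
- flask: L 0.400 M; X 2.0 mM; time 2.5 d

| run | time / d | Z / % | D / % |
|---|---|---|---|
| west | 0.250 | 49 | 51 |
| west | 0.333 | 48 | 48 |
| west | 0.500 | 48 | 47 |
| west | 0.833 | 47 | 49 |
| west | 1.25 | 43 | 50 |
| west | 2.08 | 41 | 45 |
| west | 3.00 | 39 | 43 |
| south-east | 0.167 | 49 | 50 |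
| south-east | 0.500 | 45 | 48 |
| south-east | 0.833 | 43 | 46 |
| south-east | 1.25 | 40 | 43 |
| south-east | 1.67 | 35 | 42 |
| south-east | 2.50 | 34 | 38 |
| south-east | 3.00 | 32 | 36 |

(standard deviation of a reading: 1.5 percentage points)

1. part of the Z and D charged together that has reacted at 2.5 d
2. excess of E over J in the product at 2.5 d
3. excess of D over Z among what is left of the two at 2.5 d

- X is single-handed; Z and D are mirror images of each other, charged as a racemate, each of them at the stated concentration
- steps thought possible: L + X + Z -> X + E; L + X + D -> X + J; Z <-> D; L <-> G; 2 X <-> Q
- an excess is the difference of the two amounts in percent of their sum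
- an excess is below zero if the other one leads

The west run looks nearly the same as the flask: it has the same Z, D and L, but [X] is 1 mM instead of 2.0 mM. Does double the catalyst then mean double the speed? Both runs, at their last readings, give lifetimes per day:

west: 82.0% left after 3.00 d, so 0.0662 d⁻¹

south-east: 68.0% left after 3.00 d, so 0.129 d⁻¹

A charge of X larger by a factor 4.00 makes this speed about twice as great, which is less than the rise in charge. That is the pattern when X pairs into Q, an off-cycle form, and free X goes as the root of the charge. The flask's [X] is the geometric mean of the two charges, midway between them on a log scale, so with that root law I take the root of the product of the two speeds as the pair clock, the lifetimes of Z and D together per day: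

clock = 0.0922 d⁻¹

count over 2.5 d = 0.231, so c = 20.6%

The flask's clock is 1.39 times the west clock, not 2.00 times, and at 2.5 d the west clock reckons 15.3%. The clock counts the pair, so it gives me c but not the split between Z and D.

The forecast says c 21%, eP 20% and eS 5.2%, on the ground that “Four times the catalyst gives only about twice the rate”. The flask gives c 21.3%, eP 39.8% and eS 3.78%.

    L + X + Z → X + E (k = 120 L² mol⁻² h⁻¹)
    L + X + D → X + J (k = 49.0 L² mol⁻² h⁻¹)
    Z ⇌ D (k = 0.0190 h⁻¹)
    L ⇌ G (K = 0.480, k = 0.0400 h⁻¹)
    2 X ⇌ Q, settled at all times (K = 29000 L mol⁻¹)

The flask's own count is 0.240 lifetimes against my 0.231. It stops there because Q holds nearly all of the catalyst and the run is short: with the pairing struck out c is 84.1%, and a run ten times as long reaches 82.3%. At [X] = 0.500 mM the clock runs at half speed, so the count is 0.116 and c is 10.9%. That flask computes to 11.2%.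

(The numbers in the tables are simulated with made-up constants; noise was put on by code.)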